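## Structural features

The target is a biflavone: two 2-(4-methoxyphenyl)benzopyran-4-one units, each made of ring A (benzo), ring C (pyranone) and ring B (the aryl group at C2), joined by one aryl–aryl bond from C6 of unit 1 to C8 of unit 2. Unit 1 has free hydroxyls at C5 and C7, whereas unit 2 has a free hydroxyl at C5 and a methyl ether at C7. There is no stereocentre, but the connecting bond has four ortho substituents (O5 and O7 of unit 1, the C7 methoxy group and the ring oxygen on C8a of unit 2), so rotation about it is hindered. The fragile elements are the three aryl methyl ethers, which must survive the release of three phenols, the two pyranone enones, and the electron-rich, easily oxidized ring A of each unit. The real difficulty is this tetra-ortho-substituted bond between two 1,3,5-trioxygenated rings of unsymmetrical regiochemistry, C6 on one side and C8 on the other, where a direct coupling is hindered and regiochemically ambiguous. The key step exploits ring A of unit 2, in which C8, the carbon that holds unit 1, has the methoxy-bearing C7 on one side and the oxygen-bearing ring-fusion carbon C8a on the other, and in which C5 carries the third oxygen. That is the 2-substituted 3,5-dialkoxyphenol pattern that results when a vinylketene is annulated onto an aryl ynol ether, so this ring can be grown on an alkyne at C6 of an intact unit 1.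

## Logic of the disconnections

**23 to 22.** The O–alkyl bonds at O5 and O7 of unit 1 (isopropyl) and at O5 of unit 2 (ethyl) are cut. Three phenols must stay masked during ring construction while three methyl ethers remain, so the masks are chosen to fall to one Lewis acid. The gain is an upstream sequence free of chelating phenols. The forward step must distinguish secondary-alkyl and carbonyl-chelated ethyl ethers from non-chelated aryl methyl ethers.

**22 to 20 (through 21).** The C4–C4a bond of unit 2 is cut. The ring carbon concerned is ortho to the ring oxygen, ortho to the ethoxy group and para to the methoxy group, and it is the only free position ortho to that oxygen, so the acylation has a single possible outcome. Ring C of unit 2 is reduced to the aryl vinyl ether acid 20. The forward step needs an activation mild enough for the isopropyl ethers, under which either alkene geometry can reach the cyclizable form.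

**20 to 19, then 19 to 17 plus 18.** After the trivial ester-to-acid change, the O1–C2 bond of unit 2 is cut. One conjugate addition then brings in C2, C3, C4 and ring B of unit 2 from 18. The demand is that the hindered phenoxide of 17 adds to the donor-substituted alkynoate 18 and that hydrolysis of 19 does not reverse the addition.

**17 to 8 plus 12.** The bonds C8–C8a, C6–C7 and C4a–C8a of unit 2 are cut, which takes ring A of unit 2 apart into the alkyne 8 and the four-carbon ketene precursor 12. This is the largest simplification. The hindered biaryl bond becomes an unhindered aryl–alkyne bond, and the three oxygens of the new ring arrive already differentiated as hydroxyl, methyl ether and ethyl ether. The forward step must control the orientation in which 13 and 8 unite and must leave the pyranone of 8 untouched at about 100 °C.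

**12 to 9 plus 10 (through 11).** Two ring bonds of the cyclobutenone are cut in a retro-(2+2) sense. In the forward direction 11 must be trapped by 10 faster than it dimerizes.

**8 to 4 plus 5 (through 6 and 7).** The C6–C(sp) bond is cut. Coupling of a linear acetylide tolerates two ortho alkoxy groups. The forward step requires that 7 is formed cleanly from 5 by way of 6 and that no acetylide adds to the pyranone of 4.

**4 to 3 to 2 to 1.** The O5–isopropyl bond, the C6–I bond and the O7–isopropyl bond are cut in that order. The order follows from regiochemistry: the free, chelated 5-hydroxyl steers iodination to C6, so it is capped only afterwards, and the more acidic 7-hydroxyl is alkylated first. The sequence ends at 1, which already contains rings A, B and C of unit 1.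

## Other disconnections considered

Alternative 1: Both pyranone rings are opened at the C2–C3 double bond, so the precursor is the bis(phosphorane) bis(aryl ester) A2. When A2 is heated, the ylide carbon of each unit should add to the ester carbonyl on the adjacent oxygen in an intramolecular Wittig olefination, which would close both rings C and give the tribenzyl biflavone A1.
- In its favour: two rings and both C2–C3 bonds form in one neutral thermal step, the direction of ring closure is fixed by which oxygen carries the ester, and no acid touches the benzyl ethers.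
- Against it: A2 already contains the tetra-ortho-substituted biaryl bond between two fully differentiated trioxygenated rings, so the hardest bond is left to a hindered coupling. In unit 2 the ester must sit on the oxygen next to the biaryl bond, the most crowded position. Olefination of an aryl ester by a stabilized ylide needs high temperature.
- Comparison: it is the better plan in rings formed per step and in treating both units identically, and the equal of the chosen plan in ending with one dealkylation step. It is weaker in structure, because the biaryl bond is unsolved. With the protecting-group work needed to differentiate six oxygens it is expected to be longer.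

Alternative 2: Both units are cut at C4–C4a, so the precursor is the bis(aryloxycinnamic acid) A4. Activation of both carboxyl groups of A4 should let each acyl group attack the ring carbon ortho to its ether oxygen and give the triisopropyl biflavone A3.
- In its favour: the ring closure is the same reaction as step 9 of the chosen route, used twice, so it is the equal in mechanism. Regiochemistry is secure, because the aryloxy ring of unit 1 in A4 is symmetric and that of unit 2 has one free ortho carbon. A3 carries only isopropyl masks, which should make its final dealkylation cleaner than that of 22; this is a point in its favour.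
- Against it: A4 still contains the biaryl bond with four ortho oxygens, so the hindered cross-coupling of two different trioxygenated rings has to be solved before A4 exists. Two conjugate additions are needed, one on the crowded phenol. Rings A, B and C of unit 1 are not taken from a ready-made flavone.
- Comparison: equal in the chemistry of ring C, better in the uniformity of protecting groups, weaker in structure because the key bond is again deferred, and comparable or longer in step count.

Alternative 3: Ring A of unit 2 is cut at C4a–C5, so the precursor is the pyranonyl butenoic acid A6. Activation of A6 and loss of HX should give the dienylketene A7, which closes onto the pyranone carbon in a six-electron electrocyclization and tautomerizes to the 5-hydroxy-7-methoxyflavone A5.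
- In its favour: the ring-forming event is the same pericyclic closure that ends the chosen key step, so it is the equal in mechanism. A5 carries the free 5-hydroxyl and the 7-methoxy group of the target directly, with no ethyl ether to cleave later, which is better than the chosen plan. Rings B and C of unit 2 are already in place.
- Against it: A6 is a tetrasubstituted alkene of defined (E) geometry carrying a 2,4,6-tris(benzyloxy)phenyl group, and its aryl–alkene bond is as crowded as the biaryl bond it replaces. Unit 1 must then be built on the symmetric trioxygenated ring of A5, where ring C has to close onto the oxygen para to the axis and not onto an ortho oxygen. Closure the wrong way would misplace the interflavone bond.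
- Comparison: the chosen plan keeps unit 1 intact from 1 and closes its only new pyranone at a position with no alternative. Alternative 3 is better in the oxygen pattern delivered by the key step, equal in mechanism, and weaker in the regiochemical risk and in the number of steps after the key step.

Key step: step 6

Assumption: the target is drawn without an axial descriptor, so the hindered biaryl bond is formed without stereocontrol and racemic material is the goal. Methyl 3-(4-methoxyphenyl)propiolate, 2-bromopropane, BnNMe3·ICl2 and 5,7,4'-trimethoxyflavone are taken as purchasable.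

## Route

Step 1
Reactants: 1 acacetin (5,7-dihydroxy-4'-methoxyflavone)
Product: 2 5-hydroxy-7-isopropoxy-4'-methoxyflavone
Conditions: 2-bromopropane (1.3 equiv), K2CO3, DMF, 50 °C
Reagents that add atoms: 2-bromopropane, CC(C)Br
Why: Williamson etherification; the 7-hydroxyl is the more acidic, unchelated phenol, whereas the 5-hydroxyl is held in a hydrogen bond to the C4 carbonyl, so mono-alkylation at O7 should dominate.

Step 2
Reactants: 2 5-hydroxy-7-isopropoxy-4'-methoxyflavone
Product: 3 5-hydroxy-6-iodo-7-isopropoxy-4'-methoxyflavone
Conditions: BnNMe3·ICl2 (1.1 equiv), CaCO3, CH2Cl2/MeOH, rt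
Reagents that add atoms: benzyltrimethylammonium dichloroiodate, C[N+](C)(C)Cc1ccccc1.Cl[I-]Cl
Why: Electrophilic aromatic iodination; with the 5-hydroxyl free the iodonium is delivered to the ortho carbon C6, whereas 5-O-alkylated flavones react at C8, which is why iodination precedes the second alkylation; CaCO3 buffers the HCl formed.

Step 3
Reactants: 3 5-hydroxy-6-iodo-7-isopropoxy-4'-methoxyflavone
Product: 4 6-iodo-5,7-diisopropoxy-4'-methoxyflavone
Conditions: 2-bromopropane (excess), Cs2CO3, DMF, 70 °C
Reagents that add atoms: 2-bromopropane, CC(C)Br
Why: Williamson etherification of the chelated, flanked 5-hydroxyl; the phenoxide formed with Cs2CO3 in DMF is nucleophilic enough, and excess secondary bromide compensates for loss to E2 elimination.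

Step 4
Reactants: 4 6-iodo-5,7-diisopropoxy-4'-methoxyflavone; 5 chloroacetaldehyde dimethyl acetal
Product: 8 5,7-diisopropoxy-6-(methoxyethynyl)-4'-methoxyflavone, via lithium methoxyacetylide 6 (not isolated), via methoxyethynylzinc chloride 7 (not isolated)
Conditions: 5, Et2NH/n-BuLi (LiNEt2, 3 equiv per 5), THF, 0 °C; ZnCl2 (excess), 0 °C; then 4, Pd(PPh3)4 (5 mol %), THF, rt→45 °C
Reagents that add atoms: none
Why: Two base-induced eliminations (methanol, then HCl) and deprotonation turn 5 into acetylide 6, and transmetalation to zinc gives 7 before 4 is added, so that no lithium acetylide can attack the pyranone; Negishi coupling with zerovalent palladium then forms the C6–C(sp) bond, the linear nucleophile being little affected by the two ortho isopropoxy groups.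

Step 5
Reactants: 9 acetyl chloride; 10 ethoxyacetylene
Product: 12 3-ethoxycyclobut-2-en-1-one, via ketene 11 (not isolated)
Conditions: Et3N, Et2O, 0 °C→rt, 9 added slowly to 10 (2 equiv)
Reagents that add atoms: none
Why: Dehydrochlorination of 9 gives ketene 11 at low stationary concentration, and its (2+2) ketene–alkyne cycloaddition with the strongly nucleophilic ynol ether 10 should outrun dimerization; the oxygen-polarized CH terminus of 10 bonds to the ketene carbonyl carbon, which places the ethoxy group at C3.

Step 6
Reactants: 8 5,7-diisopropoxy-6-(methoxyethynyl)-4'-methoxyflavone; 12 3-ethoxycyclobut-2-en-1-one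
Product: 17 6-(4-ethoxy-2-hydroxy-6-methoxyphenyl)-5,7-diisopropoxy-4'-methoxyflavone, via vinylketene 13 (not isolated), via vinylcyclobutenone 14 (not isolated), via dienylketene 15 (not isolated), via cyclohexadienone 16 (not isolated)
Conditions: 12 (2 equiv), PhMe, 80 °C then 110 °C, sealed tube
Reagents that add atoms: none
Why: Danheiser benzannulation, the thermal union of a cyclobutenone with a heteroatom-substituted alkyne. Four-electron electrocyclic opening of 12 gives vinylketene 13, whose ketene C=C bond adds across the triple bond of 8 in a regioselective (2+2) cycloaddition to give 14. A second four-electron opening of 14 gives dienylketene 15, and ring A of unit 2 is then closed by a thermal six-electron (disrotatory) electrocyclization in which the ketene carbon bonds to the terminal CH2 to give 16, which tautomerizes irreversibly to phenol 17. The one selectivity needed is the orientation of the (2+2) union: donation from the methoxy oxygen makes the flavonyl-bearing alkyne carbon the nucleophilic one, so it joins the electrophilic ketene carbonyl carbon and the flavonyl group is placed between the new hydroxyl and the methoxy group. No stereocentre is created, since the sp3 carbon of 14 is lost on ring opening. A methyl ynol ether is chosen because it has no β-hydrogen for retro-ene loss of an alkene at these temperatures, and the neutral medium should leave the pyranone and the isopropyl ethers of unit 1 untouched. The closest known reaction type is the benzannulation of 3-substituted cyclobutenones with 1-alkoxyalkynes to give 2-substituted 3-alkoxyphenols. The new ring carries three different oxygens: a free hydroxyl for ring C, the methyl ether of the target, and an ethyl ether that chelation-assisted cleavage removes later.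

Step 7
Reactants: 17 6-(4-ethoxy-2-hydroxy-6-methoxyphenyl)-5,7-diisopropoxy-4'-methoxyflavone; 18 methyl 3-(4-methoxyphenyl)propiolate
Product: 19 methyl (Z)-3-[5-ethoxy-2-(5,7-diisopropoxy-4'-methoxyflavon-6-yl)-3-methoxyphenoxy]-3-(4-methoxyphenyl)acrylate
Conditions: 18 (1.5 equiv), Cs2CO3 (0.5 equiv), DMF, 80 °C
Reagents that add atoms: none
Why: Base-catalysed oxa-Michael addition of the only phenol of 17 to the β-carbon of the alkynoate; anti addition should favour the (Z) isomer drawn, and the geometry is not critical because the acid of step 9 can equilibrate it.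

Step 8
Reactants: 19 methyl (Z)-3-[5-ethoxy-2-(5,7-diisopropoxy-4'-methoxyflavon-6-yl)-3-methoxyphenoxy]-3-(4-methoxyphenyl)acrylate
Product: 20 (Z)-3-[5-ethoxy-2-(5,7-diisopropoxy-4'-methoxyflavon-6-yl)-3-methoxyphenoxy]-3-(4-methoxyphenyl)acrylic acid
Conditions: LiOH, THF/MeOH/H2O, 40 °C; then 1 M HCl, 0 °C
Reagents that add atoms: lithium hydroxide, [Li+].[OH-]
Why: Saponification by acyl–oxygen cleavage; the β-aryloxy, β-aryl acrylate is a poor acceptor for hydroxide at the β-carbon, so the ether linkage should survive, and cold, brief acidification spares the enol ether.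

Step 9
Reactants: 20 (Z)-3-[5-ethoxy-2-(5,7-diisopropoxy-4'-methoxyflavon-6-yl)-3-methoxyphenoxy]-3-(4-methoxyphenyl)acrylic acid
Product: 22 5''-ethoxy-5,7-diisopropoxy-7'',4',4'''-trimethoxy-6,8''-biflavone, via mixed trifluoroacetic anhydride 21 (not isolated)
Conditions: TFAA, TfOH (cat.), CH2Cl2, 0 °C→rt
Reagents that add atoms: none
Why: Intramolecular Friedel–Crafts acylation through mixed anhydride 21 closes ring C of unit 2 at C4a, the only free carbon ortho to the aryloxy oxygen and one further activated by an ortho ethoxy and a para methoxy group; the acid allows E/Z equilibration of the enol ether, and the 4-methoxyphenyl ring is not a competitive nucleophile.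

Step 10
Reactants: 22 5''-ethoxy-5,7-diisopropoxy-7'',4',4'''-trimethoxy-6,8''-biflavone
Product: 23 5,7,5''-trihydroxy-7'',4',4'''-trimethoxy-6,8''-biflavone (target)
Conditions: BCl3 (excess), CH2Cl2, −78 °C→rt; MeOH then H2O
Reagents that add atoms: none
Why: Lewis-acid ether cleavage; BCl3 ionizes secondary isopropyl aryl ethers readily and cleaves the ethyl ether peri to the C4 carbonyl of unit 2 through a six-membered boron chelate, whereas the three non-chelated aryl methyl ethers should survive at or below room temperature.

## Compound list

1 | acacetin (5,7-dihydroxy-4'-methoxyflavone) | COc1ccc(cc1)-c1cc(=O)c2c(O)cc(O)cc2o1 | starting material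
2 | 5-hydroxy-7-isopropoxy-4'-methoxyflavone | COc1ccc(cc1)-c1cc(=O)c2c(O)cc(OC(C)C)cc2o1 | intermediate
3 | 5-hydroxy-6-iodo-7-isopropoxy-4'-methoxyflavone | COc1ccc(cc1)-c1cc(=O)c2c(O)c(I)c(OC(C)C)cc2o1 | intermediate
4 | 6-iodo-5,7-diisopropoxy-4'-methoxyflavone | COc1ccc(cc1)-c1cc(=O)c2c(OC(C)C)c(I)c(OC(C)C)cc2o1 | intermediate
5 | chloroacetaldehyde dimethyl acetal | COC(CCl)OC | starting material
6 | lithium methoxyacetylide | [Li]C#COC | intermediate
7 | methoxyethynylzinc chloride | COC#C[Zn]Cl | intermediate
8 | 5,7-diisopropoxy-6-(methoxyethynyl)-4'-methoxyflavone | COC#Cc1c(OC(C)C)cc2oc(-c3ccc(OC)cc3)cc(=O)c2c1OC(C)C | intermediate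
9 | acetyl chloride | CC(=O)Cl | starting material
10 | ethoxyacetylene | C#COCC | starting material
11 | ketene | C=C=O | intermediate
12 | 3-ethoxycyclobut-2-en-1-one | CCOC1=CC(=O)C1 | intermediate
13 | 3-ethoxybuta-1,3-dien-1-one (vinylketene) | C=C(OCC)C=C=O | intermediate
14 | 4-(1-ethoxyvinyl)-2-(5,7-diisopropoxy-4'-methoxyflavon-6-yl)-3-methoxycyclobut-2-en-1-one (racemic, transient) | C=C(OCC)C1C(OC)=C(C1=O)c1c(OC(C)C)cc2oc(-c3ccc(OC)cc3)cc(=O)c2c1OC(C)C | intermediate
15 | 5-ethoxy-2-(5,7-diisopropoxy-4'-methoxyflavon-6-yl)-3-methoxyhexa-1,3,5-trien-1-one (dienylketene, ketene and ethoxyvinyl arms cis) | C=C(OCC)/C=C(OC)\C(=C=O)c1c(OC(C)C)cc2oc(-c3ccc(OC)cc3)cc(=O)c2c1OC(C)C | intermediate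
16 | 5-ethoxy-2-(5,7-diisopropoxy-4'-methoxyflavon-6-yl)-3-methoxycyclohexa-2,4-dien-1-one | CCOC1=CC(OC)=C(C(=O)C1)c1c(OC(C)C)cc2oc(-c3ccc(OC)cc3)cc(=O)c2c1OC(C)C | intermediate
17 | 6-(4-ethoxy-2-hydroxy-6-methoxyphenyl)-5,7-diisopropoxy-4'-methoxyflavone | COc1cc(OCC)cc(O)c1-c1c(OC(C)C)cc2oc(-c3ccc(OC)cc3)cc(=O)c2c1OC(C)C | intermediate
18 | methyl 3-(4-methoxyphenyl)propiolate | COC(=O)C#Cc1ccc(OC)cc1 | starting material
19 | methyl (Z)-3-[5-ethoxy-2-(5,7-diisopropoxy-4'-methoxyflavon-6-yl)-3-methoxyphenoxy]-3-(4-methoxyphenyl)acrylate | COC(=O)/C=C(\Oc1cc(OCC)cc(OC)c1-c1c(OC(C)C)cc2oc(-c3ccc(OC)cc3)cc(=O)c2c1OC(C)C)c1ccc(OC)cc1 | intermediate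
20 | (Z)-3-[5-ethoxy-2-(5,7-diisopropoxy-4'-methoxyflavon-6-yl)-3-methoxyphenoxy]-3-(4-methoxyphenyl)acrylic acid | OC(=O)/C=C(\Oc1cc(OCC)cc(OC)c1-c1c(OC(C)C)cc2oc(-c3ccc(OC)cc3)cc(=O)c2c1OC(C)C)c1ccc(OC)cc1 | intermediate
21 | mixed anhydride of 20 with trifluoroacetic acid | FC(F)(F)C(=O)OC(=O)/C=C(\Oc1cc(OCC)cc(OC)c1-c1c(OC(C)C)cc2oc(-c3ccc(OC)cc3)cc(=O)c2c1OC(C)C)c1ccc(OC)cc1 | intermediate
22 | 5''-ethoxy-5,7-diisopropoxy-7'',4',4'''-trimethoxy-6,8''-biflavone | COc1ccc(-c2cc(=O)c3c(OC(C)C)c(-c4c(OC)cc(OCC)c5c(=O)cc(-c6ccc(OC)cc6)oc45)c(OC(C)C)cc3o2)cc1 | intermediate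
23 | 5,7,5''-trihydroxy-7'',4',4'''-trimethoxy-6,8''-biflavone | COc1ccc(-c2cc(=O)c3c(O)c(-c4c(OC)cc(O)c5c(=O)cc(-c6ccc(OC)cc6)oc45)c(O)cc3o2)cc1 | target

## Step count and least certain steps

Total: 10 steps. Longest linear sequence: 9 steps (steps 1, 2, 3, 4, 6, 7, 8, 9, 10 from 1); step 5 is a one-step branch.

**Step 6 (key step).** The most likely failure is a slow (2+2) union, because the nucleophilic alkyne carbon of 8 is shielded by two ortho isopropoxy groups; the vinylketene would then be consumed by dimerization or polymerization. Two lesser risks are acylation of the newly formed phenol by excess vinylketene, which a mild methanolysis at work-up (K2CO3, MeOH) would reverse, and thermal oligomerization of the ynol ether. The fallback gives up the ring construction and makes the biaryl bond by cross-coupling; it sets out from 4 and comes back to the route at 23. Commercial 5,7,4'-trimethoxyflavone F1 would be iodinated with I2 and CF3CO2Ag in CH2Cl2, where a fully alkylated ring A reacts at C8, to give 8-iodo-5,7,4'-trimethoxyflavone F2. Miyaura borylation of F2 (B2pin2, PdCl2(dppf), KOAc, dioxane, 90 °C) would give 5,7,4'-trimethoxyflavone-8-boronic acid pinacol ester F3. Suzuki–Miyaura coupling of F3 with 4 (Pd(OAc)2, SPhos, K3PO4, PhMe/H2O, 100 °C) would give 5,7-diisopropoxy-5'',7'',4',4'''-tetramethoxy-6,8''-biflavone F4. BCl3 would then remove both isopropyl groups of F4 and, through the carbonyl chelate, its 5''-methyl group to give 23. The weakness of this detour is the tetra-ortho-substituted coupling of the protodeboronation-prone boronate F3, which is the reason it is not the first choice.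

**Step 4.** The likely failures are incomplete formation of the zinc acetylide from the acetal (leaving lithium acetylide, alkoxide and amine that can attack the pyranone), slow turnover at the doubly ortho-substituted iodide, and hydration or oligomerization of the acid- and heat-sensitive ynol ether during isolation. The fallback sets out from 4 and 5 and returns at 8. Acetylide 6, made as in step 4, would be quenched with Bu3SnCl to give distillable tributyl(methoxyethynyl)stannane F5. F5 would then be coupled with 4 under Stille conditions (Pd(PPh3)4, PhMe, 80 °C), with no amine, alkoxide or lithium species present, to give 8.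

**Step 5.** Ketene generated from acetyl chloride and an amine tends to dimerize or to be diverted through acylammonium species before the cycloaddition takes place. The fallback sets out from 10 and returns at 12. Treatment of Cl3CCOCl with activated Zn in Et2O would generate dichloroketene F6 in the presence of 10, and the (2+2) cycloaddition of F6 with 10 would give 4,4-dichloro-3-ethoxycyclobut-2-en-1-one F7. Reduction of F7 with Zn in AcOH/TMEDA/EtOH would then remove both chlorines and give 12.

**Step 7.** Conjugate addition of a phenoxide crowded by the neighbouring biaryl to an alkynoate deactivated by its 4-methoxyphenyl group may be slow, and prolonged heating with base may erode the material. The fallback builds ring C by the chalcone route; it sets out from 17 and comes back at 22. C-Acetylation of 17 ortho to its hydroxyl (Ac2O, BF3·OEt2, the boron chelate holding the acyl group next to the phenol oxygen) would give 6-(3-acetyl-4-ethoxy-2-hydroxy-6-methoxyphenyl)-5,7-diisopropoxy-4'-methoxyflavone F8. Claisen–Schmidt condensation of F8 with 4-methoxybenzaldehyde (KOH, EtOH) would give 6-{4-ethoxy-2-hydroxy-6-methoxy-3-[(E)-3-(4-methoxyphenyl)prop-2-enoyl]phenyl}-5,7-diisopropoxy-4'-methoxyflavone F9. Oxidative cyclization of F9 (I2 cat., DMSO, 120 °C) would close ring C and give 22. The weakness is competing acylation at the position para to the hydroxyl.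

**Step 10.** The ethyl ether peri to the carbonyl may be cleaved incompletely under conditions mild enough to keep the methyl ethers, or a methyl ether may be lost if the reaction is forced. The fallback separates the two tasks; it sets out from 22 and returns at 23. Brief treatment of 22 with BCl3 at −78 °C should remove only the isopropyl groups and give 5''-ethoxy-5,7-dihydroxy-7'',4',4'''-trimethoxy-6,8''-biflavone F10. The remaining chelated ethyl ether of F10 would then be cleaved with AlCl3 in MeCN at 50 °C, a reagent selective for ethers peri to a carbonyl, and acidic work-up would give 23.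

## Further compounds

F1 | step 6 | 5,7,4'-trimethoxyflavone | COc1ccc(cc1)-c1cc(=O)c2c(OC)cc(OC)cc2o1
F2 | step 6 | 8-iodo-5,7,4'-trimethoxyflavone | COc1ccc(cc1)-c1cc(=O)c2c(OC)cc(OC)c(I)c2o1
F3 | step 6 | 5,7,4'-trimethoxyflavone-8-boronic acid pinacol ester | COc1ccc(cc1)-c1cc(=O)c2c(OC)cc(OC)c(B3OC(C)(C)C(C)(C)O3)c2o1
F4 | step 6 | 5,7-diisopropoxy-5'',7'',4',4'''-tetramethoxy-6,8''-biflavone | COc1ccc(-c2cc(=O)c3c(OC(C)C)c(-c4c(OC)cc(OC)c5c(=O)cc(-c6ccc(OC)cc6)oc45)c(OC(C)C)cc3o2)cc1
F5 | step 4 | tributyl(methoxyethynyl)stannane | CCCC[Sn](CCCC)(CCCC)C#COC
F6 | step 5 | dichloroketene | ClC(Cl)=C=O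
F7 | step 5 | 4,4-dichloro-3-ethoxycyclobut-2-en-1-one | CCOC1=CC(=O)C1(Cl)Cl
F8 | step 7 | 6-(3-acetyl-4-ethoxy-2-hydroxy-6-methoxyphenyl)-5,7-diisopropoxy-4'-methoxyflavone | CC(=O)c1c(O)c(-c2c(OC(C)C)cc3oc(-c4ccc(OC)cc4)cc(=O)c3c2OC(C)C)c(OC)cc1OCC
F9 | step 7 | 6-{4-ethoxy-2-hydroxy-6-methoxy-3-[(E)-3-(4-methoxyphenyl)prop-2-enoyl]phenyl}-5,7-diisopropoxy-4'-methoxyflavone | COc1ccc(/C=C/C(=O)c2c(O)c(-c3c(OC(C)C)cc4oc(-c5ccc(OC)cc5)cc(=O)c4c3OC(C)C)c(OC)cc2OCC)cc1
F10 | step 10 | 5''-ethoxy-5,7-dihydroxy-7'',4',4'''-trimethoxy-6,8''-biflavone | COc1ccc(-c2cc(=O)c3c(O)c(-c4c(OC)cc(OCC)c5c(=O)cc(-c6ccc(OC)cc6)oc45)c(O)cc3o2)cc1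
A1 | alternative 1 | 5,7,5''-tris(benzyloxy)-7'',4',4'''-trimethoxy-6,8''-biflavone | COc1ccc(-c2cc(=O)c3c(OCc4ccccc4)c(-c4c(OC)cc(OCc5ccccc5)c5c(=O)cc(-c6ccc(OC)cc6)oc45)c(OCc4ccccc4)cc3o2)cc1
A2 | alternative 1 | biaryl bis(triphenylphosphoranylideneacetyl) bis(4-methoxybenzoate), open form of A1 | COc1ccc(cc1)C(=O)Oc1cc(OCc2ccccc2)c(-c2c(OC)cc(OCc3ccccc3)c(C(=O)C=P(c3ccccc3)(c3ccccc3)c3ccccc3)c2OC(=O)c2ccc(OC)cc2)c(OCc2ccccc2)c1C(=O)C=P(c1ccccc1)(c1ccccc1)c1ccccc1
A3 | alternative 2 | 5,7,5''-triisopropoxy-7'',4',4'''-trimethoxy-6,8''-biflavone | COc1ccc(-c2cc(=O)c3c(OC(C)C)c(-c4c(OC)cc(OC(C)C)c5c(=O)cc(-c6ccc(OC)cc6)oc45)c(OC(C)C)cc3o2)cc1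
A4 | alternative 2 | biaryl bis[(Z)-3-aryloxy-3-(4-methoxyphenyl)acrylic acid], open form of A3 | OC(=O)/C=C(\Oc1cc(OC(C)C)c(-c2c(OC)cc(OC(C)C)cc2O/C(=C\C(O)=O)c2ccc(OC)cc2)c(OC(C)C)c1)c1ccc(OC)cc1
A5 | alternative 3 | 5-hydroxy-7,4'-dimethoxy-8-[2,4,6-tris(benzyloxy)phenyl]flavone | COc1ccc(-c2cc(=O)c3c(O)cc(OC)c(-c4c(OCc5ccccc5)cc(OCc5ccccc5)cc4OCc4ccccc4)c3o2)cc1
A6 | alternative 3 | (E)-3-methoxy-4-[6-(4-methoxyphenyl)-4-oxo-4H-pyran-2-yl]-4-[2,4,6-tris(benzyloxy)phenyl]but-3-enoic acid | OC(=O)C/C(OC)=C(\c1cc(=O)cc(-c2ccc(OC)cc2)o1)c1c(OCc2ccccc2)cc(OCc2ccccc2)cc1OCc1ccccc1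
A7 | alternative 3 | (E)-3-methoxy-4-[6-(4-methoxyphenyl)-4-oxo-4H-pyran-2-yl]-4-[2,4,6-tris(benzyloxy)phenyl]buta-1,3-dien-1-one (dienylketene from A6) | O=C=C/C(OC)=C(\c1cc(=O)cc(-c2ccc(OC)cc2)o1)c1c(OCc2ccccc2)cc(OCc2ccccc2)cc1OCc1ccccc1
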